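**Plan**
Side chain locants: C1' (on ring C4) to C16' (terminal CH3), AcO on C15'; ring: O1, C2(=O), C3(CH3), C4, C5H2.
Retrosynthesis cuts, in order: (i) the C8'–C9' CH2–CH2 bond in the middle of the (CH2)14 tether (alkyl–alkyl coupling); (ii) the ring C4–C1' bond (sp2–sp3 coupling to a 4-bromofuranone); (iii) the acetate ester and the C13'–C14' bond (epoxide opening).
Forward: the 3-methylfuran-2(5H)-one ring is bought as 3-methyltetronic acid and never built. The chain is joined C13'–C14' first (left half), C4–C1' second (right half) and C8'–C9' last, which gives the target directly, with no protecting groups.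
Enabling feature: C8' and C9' are plain methylenes, seven CH2 from ring C4 and five CH2 from the C15' carbinol carbon. One can therefore come from a terminal alkene (as a primary alkylborane) and the other from a primary bromide, while the remote secondary acetate and the tetrasubstituted butenolide tolerate the coupling.
Stereochemistry: the single stereocentre (C15', S) comes from (S)-propylene oxide; its C–O bond is never broken.

Key step: step 5

Assumption: 3-methyltetronic acid (6) is taken as a purchasable building block and reacts through its 4-hydroxy enol form.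

**Step 1**
Reactants: 1 (S)-2-methyloxirane ((S)-propylene oxide); 2 5-bromopent-1-ene
Product: 4 (S)-oct-7-en-2-ol, via pent-4-enylmagnesium bromide 3 (not isolated)
Conditions: 2, Mg, THF, rt; then CuI (10 mol %), 1, −30 → 0 °C; H2O/NH4Cl work-up
Reagents that add atoms: none
Why: Copper-catalysed Grignard opening of a terminal epoxide is an SN2 attack at the unsubstituted CH2 carbon, so the C–O bond of the stereocentre is untouched and the (S) configuration of 1 should pass unchanged into 4.

**Step 2**
Reactants: 4 (S)-oct-7-en-2-ol
Product: 5 (S)-oct-7-en-2-yl acetate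
Conditions: Ac2O, pyridine, DMAP (cat.), CH2Cl2, 0 °C → rt
Reagents that add atoms: acetic anhydride, CC(=O)OC(C)=O
Why: DMAP-catalysed O-acetylation of a secondary alcohol takes place at oxygen, so the configuration at C2 is retained.

**Step 3**
Reactants: 6 3-methyltetronic acid (4-hydroxy-3-methylfuran-2(5H)-one)
Product: 7 4-bromo-3-methylfuran-2(5H)-one
Conditions: (COBr)2, DMF, CH2Cl2, 0 °C → rt
Reagents that add atoms: oxalyl bromide, O=C(Br)C(=O)Br
Why: Vilsmeier-type deoxybromination of a vinylogous acid: the enol oxygen is activated by the bromoiminium salt formed from DMF and oxalyl bromide, and bromide then replaces it at C4 by addition–elimination.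

**Step 4**
Reactants: 8 8-bromooct-1-ene; 7 4-bromo-3-methylfuran-2(5H)-one
Product: 10 4-(8-bromooctyl)-3-methylfuran-2(5H)-one, via 9-(8-bromooctyl)-9-borabicyclo[3.3.1]nonane 9 (not isolated)
Conditions: 8, 9-BBN, THF, 0 °C → rt; then 7, PdCl2(dppf)·CH2Cl2 (5 mol %), AsPh3, Cs2CO3, DMF/H2O, rt
Reagents that add atoms: none
Why: Anti-Markovnikov hydroboration of the terminal alkene followed by B-alkyl Suzuki–Miyaura coupling should work because Pd(0)/dppf inserts into the activated C(sp2)–Br bond of the β-bromo enoate much faster than into the primary C(sp3)–Br bond, which is kept for step 5.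

**Step 5**
Reactants: 5 (S)-oct-7-en-2-yl acetate; 10 4-(8-bromooctyl)-3-methylfuran-2(5H)-one
Product: 12 (S)-16-(4-methyl-5-oxo-2,5-dihydrofuran-3-yl)hexadecan-2-yl acetate, via (S)-8-(9-borabicyclo[3.3.1]nonan-9-yl)octan-2-yl acetate 11 (not isolated)
Conditions: 5, 9-BBN, THF, rt; then 10, Pd(OAc)2 (4 mol %), PCy3 (8 mol %), K3PO4·H2O, THF, rt
Reagents that add atoms: none
Why: 9-BBN adds to the terminal alkene of 5 with boron on the end carbon only, and the primary B-alkyl-9-BBN 11 is coupled in the same flask: electron-rich Pd(0)/PCy3 inserts into the primary C–Br bond of 10 by an SN2-type oxidative addition, the base-activated borate transfers its primary alkyl group to palladium, and reductive elimination forms the C8'–C9' C(sp3)–C(sp3) bond. The closest known reaction type is the room-temperature Suzuki–Miyaura coupling of primary alkyl bromides bearing β-hydrogens with B-alkyl-9-BBN reagents under Pd/trialkylphosphine catalysis. No ring is closed and no stereocentre is created; C15' lies six carbons from the reacting centre, its C–O bond is not involved, and it keeps the (S) configuration from step 1. The step needs hydroboration of the alkene in preference to the acetate carbonyl (secured by the low reactivity of 9-BBN towards esters at rt and by using no excess of borane), and reductive elimination faster than β-hydride elimination (secured by the bulky, strongly donating PCy3). It also needs the furanone to stay inert, which is expected because the tetrasubstituted, electron-poor C3=C4 bond binds Pd(0) poorly and solid K3PO4·H2O at rt should spare both the lactone and the acetate. The target forms directly, with both polar end groups already in their final form.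

**Compound list**
1 | (S)-2-methyloxirane ((S)-propylene oxide) | C[C@H]1CO1 | starting material
2 | 5-bromopent-1-ene | C=CCCCBr | starting material
3 | pent-4-enylmagnesium bromide | C=CCCC[Mg]Br | intermediate (not isolated)
4 | (S)-oct-7-en-2-ol | C[C@H](O)CCCCC=C | intermediate
5 | (S)-oct-7-en-2-yl acetate | CC(=O)O[C@@H](C)CCCCC=C | intermediate
6 | 3-methyltetronic acid (4-hydroxy-3-methylfuran-2(5H)-one) | CC1=C(O)COC1=O | starting material
7 | 4-bromo-3-methylfuran-2(5H)-one | CC1=C(Br)COC1=O | intermediate
8 | 8-bromooct-1-ene | C=CCCCCCCBr | starting material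
9 | 9-(8-bromooctyl)-9-borabicyclo[3.3.1]nonane | BrCCCCCCCCB1C2CCCC1CCC2 | intermediate (not isolated)
10 | 4-(8-bromooctyl)-3-methylfuran-2(5H)-one | CC1=C(CCCCCCCCBr)COC1=O | intermediate
11 | (S)-8-(9-borabicyclo[3.3.1]nonan-9-yl)octan-2-yl acetate | CC(=O)O[C@@H](C)CCCCCCB1C2CCCC1CCC2 | intermediate (not isolated)
12 | (S)-16-(4-methyl-5-oxo-2,5-dihydrofuran-3-yl)hexadecan-2-yl acetate | CC(=O)O[C@@H](C)CCCCCCCCCCCCCCC1=C(C)C(=O)OC1 | target

**Totals**
Total step count: 5. Longest linear sequence: 3 steps (1 → 2 → 5, or 3 → 4 → 5).

**Steps most likely to fail**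

Step 5. Transmetalation of the B-alkyl-9-BBN may be slow, so that β-hydride elimination or protodehalogenation of the alkylpalladium species takes over; the furanone may also degrade slowly through base-induced enolisation at C5. The fallback makes the junction as an alkene by cross-metathesis and then saturates it; it sets out from 7 and 5 and comes back at 12. Deca-1,9-diene (bought, used in excess) would be monohydroborated with 9-BBN to 9-(dec-9-en-1-yl)-9-borabicyclo[3.3.1]nonane F1. F1 would be coupled with 7 under the conditions of step 4 to give 4-(dec-9-en-1-yl)-3-methylfuran-2(5H)-one F2. Cross-metathesis of F2 with an excess of 5 (Grubbs second-generation catalyst, CH2Cl2, 40 °C, ethene lost) should give (S)-16-(4-methyl-5-oxo-2,5-dihydrofuran-3-yl)hexadec-7-en-2-yl acetate F3 as an E/Z mixture. The junction is displaced by one carbon (C9'=C10'), which no longer matters after reduction. Both isomers should converge on 12 on hydrogenation with H2/RhCl(PPh3)3 (benzene/EtOH, rt), which is expected to leave the tetrasubstituted conjugated ring alkene alone.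

Step 4. The primary C–Br bond may be lost during the basic palladium coupling, by competing oxidative addition, substitution by carbonate or hydroxide, or elimination. The fallback carries the chain end as a silyl ether and installs the bromide afterwards; it sets out from 7 and comes back at 10. Oct-7-en-1-ol (bought) would be silylated (TBSCl, imidazole, CH2Cl2) to tert-butyldimethyl(oct-7-en-1-yloxy)silane F4. Hydroboration with 9-BBN would give 9-[8-(tert-butyldimethylsilyloxy)octyl]-9-borabicyclo[3.3.1]nonane F5, which would be coupled with 7 as in step 4 to 4-[8-(tert-butyldimethylsilyloxy)octyl]-3-methylfuran-2(5H)-one F6. Desilylation with HF·pyridine (THF, 0 °C) should give 4-(8-hydroxyoctyl)-3-methylfuran-2(5H)-one F7, and Appel bromination (CBr4, PPh3, CH2Cl2, 0 °C) should return 10.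

Step 3. The oxygen-to-bromine exchange may stall at the O-activated enol stage, or the vinylogous acyl bromide may hydrolyse back to the tetronic acid on work-up. The fallback keeps the enol oxygen and turns it into the leaving group; it sets out from 6 and comes back at 10. O-Sulfonylation of 6 (Tf2O, i-Pr2NEt, CH2Cl2, −78 °C) should give 4-methyl-5-oxo-2,5-dihydrofuran-3-yl trifluoromethanesulfonate F8. F8 would take the place of 7 in the coupling with borane 9 (PdCl2(dppf), K3PO4·H2O, THF, 50 °C; alkenyl triflate/B-alkyl-9-BBN Suzuki coupling) to give 10.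

**Further compounds**
F1 | step 5 | 9-(dec-9-en-1-yl)-9-borabicyclo[3.3.1]nonane | C=CCCCCCCCCB1C2CCCC1CCC2
F2 | step 5 | 4-(dec-9-en-1-yl)-3-methylfuran-2(5H)-one | CC1=C(CCCCCCCCC=C)COC1=O
F3 | step 5 | (S)-16-(4-methyl-5-oxo-2,5-dihydrofuran-3-yl)hexadec-7-en-2-yl acetate (E/Z mixture) | CC(=O)O[C@@H](C)CCCCC=CCCCCCCCCC1=C(C)C(=O)OC1
F4 | step 4 | tert-butyldimethyl(oct-7-en-1-yloxy)silane | C=CCCCCCCO[Si](C)(C)C(C)(C)C
F5 | step 4 | 9-[8-(tert-butyldimethylsilyloxy)octyl]-9-borabicyclo[3.3.1]nonane | CC(C)(C)[Si](C)(C)OCCCCCCCCB1C2CCCC1CCC2
F6 | step 4 | 4-[8-(tert-butyldimethylsilyloxy)octyl]-3-methylfuran-2(5H)-one | CC1=C(CCCCCCCCO[Si](C)(C)C(C)(C)C)COC1=O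
F7 | step 4 | 4-(8-hydroxyoctyl)-3-methylfuran-2(5H)-one | CC1=C(CCCCCCCCO)COC1=O
F8 | step 3 | 4-methyl-5-oxo-2,5-dihydrofuran-3-yl trifluoromethanesulfonate | CC1=C(OS(=O)(=O)C(F)(F)F)COC1=O
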